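**Strategy.** The plan rests on closing ring A last, at the C1–C10 bond, by a 6-endo radical cyclisation. A tertiary C10 radical, generated in a preformed ring B by photocatalytic fragmentation of a cesium oxalate, attacks the CH2 terminus (C1) of a 2-(phenylsulfonyl)allyl arm carried by the quaternary C4. The step exploits the fully substituted ring-fusion carbon C10, flanked by equatorial groups at C5 and C9 of ring B, and creates the C10 quaternary stereocentre, the axial C20 methyl group and the trans-decalin in one operation. The precursor is a monocyclic 4-methylidenecyclohexyl tertiary oxalate, built by butenolide-templated C4/C5 construction and a carbonyl-ene closure of ring B that installs the C8(17) alkene.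

Key step: step 13

Remark: atoms are numbered as in labdane (C17 = exocyclic CH2, C19 = carboxyl carbon, C20 = angular methyl). The target is (4S,5R,9S,10R,13S)-15-(formyloxy)labd-8(17)-en-19-oic acid. Centres that are destroyed later (carbinol carbon in 5–7, C4 in 15, C2 in 26) are carried as epimer mixtures and drawn without a descriptor.

Step 1
Reactants: 1 (S)-citronellol
Product: 2 tert-butyl{[(3S)-3,7-dimethyloct-6-en-1-yl]oxy}diphenylsilane
Conditions: TBDPSCl, imidazole, DMF, rt
Reagents that add atoms: tert-butyl(chloro)diphenylsilane, CC(C)(C)[Si](Cl)(c1ccccc1)c1ccccc1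
Why: Silylation of the primary alcohol; the C13 stereocentre is taken from the chiral pool and is not touched in any later step.

Step 2
Reactants: 2 tert-butyl{[(3S)-3,7-dimethyloct-6-en-1-yl]oxy}diphenylsilane
Product: 3 (4S)-6-[(tert-butyldiphenylsilyl)oxy]-4-methylhexanal
Conditions: O3, CH2Cl2, −78 °C; then PPh3
Reagents that add atoms: ozone, [O-][O+]=O
Why: Ozonolysis with reductive work-up cleaves the only alkene and gives the aldehyde whose carbonyl carbon becomes C9.

Step 3
Reactants: 3 (4S)-6-[(tert-butyldiphenylsilyl)oxy]-4-methylhexanal; 4 prop-1-en-2-ylmagnesium bromide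
Product: 6 (6S)-8-[(tert-butyldiphenylsilyl)oxy]-2,6-dimethyloct-1-en-3-yl acetate, via bromomagnesium alkoxide 5 (not isolated)
Conditions: THF, −78 → 0 °C; then Ac2O, DMAP (cat.), 0 °C → rt
Reagents that add atoms: acetic anhydride, CC(=O)OC(C)=O
Why: Grignard 1,2-addition followed by acetylation of the alkoxide in the same flask; the new carbinol centre is uncontrolled and irrelevant because it becomes sp2 in step 4.

Step 4
Reactants: 6 (6S)-8-[(tert-butyldiphenylsilyl)oxy]-2,6-dimethyloct-1-en-3-yl acetate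
Product: 9 (4E,8S)-10-[(tert-butyldiphenylsilyl)oxy]-4,8-dimethyldec-4-enoic acid, via silyl ketene acetal 7 (not isolated), via trimethylsilyl ester 8 (not isolated)
Conditions: LiN(i-Pr)2 (commercial solution), TMSCl, THF, −78 → 60 °C; then dilute aq. HCl
Reagents that add atoms: none
Why: Ireland–Claisen rearrangement through a chair transition state with the alkyl chain equatorial should give the (E)-trisubstituted C8=C9 alkene, the geometry that step 11 converts into the C9 configuration.

Step 5
Reactants: 10 (2R)-but-3-en-2-ol; 11 methacryloyl chloride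
Product: 12 (2R)-but-3-en-2-yl 2-methylprop-2-enoate
Conditions: Et3N, DMAP (cat.), CH2Cl2, 0 °C
Reagents that add atoms: none
Why: Acylation of the secondary allylic alcohol with retention of its configuration.

Step 6
Reactants: 12 (2R)-but-3-en-2-yl 2-methylprop-2-enoate
Product: 13 (5R)-3,5-dimethylfuran-2(5H)-one
Conditions: second-generation Grubbs catalyst RuCl2(=CHPh)(PCy3)(H2IMes) (5 mol %), CH2Cl2, 40 °C
Reagents that add atoms: none
Why: Ring-closing metathesis to the α-methyl butenolide; its stereocentre (future C10) will steer the configuration of C5.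

Step 7
Reactants: 9 (4E,8S)-10-[(tert-butyldiphenylsilyl)oxy]-4,8-dimethyldec-4-enoic acid; 13 (5R)-3,5-dimethylfuran-2(5H)-one
Product: 15 (4S,5R)-4-{(3E,7S)-9-[(tert-butyldiphenylsilyl)oxy]-3,7-dimethylnon-3-en-1-yl}-3,5-dimethyloxolan-2-one, via N-acyloxyphthalimide 14 (not isolated)
Conditions: N-hydroxyphthalimide, DIC, DMAP (cat.), CH2Cl2, rt; then 13 (5 equiv), Ru(bpy)3(PF6)2 (1 mol %), Hantzsch ester, i-Pr2NEt, blue LEDs, rt
Reagents that add atoms: none
Why: Decarboxylative Giese reaction of the redox-active ester: the primary C6 radical adds to the unsubstituted β-carbon of the butenolide anti to its ring methyl group, which sets C5, while the excess of acceptor is meant to keep capture faster than reversible 3-exo closure of the homoallylic radical.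

Step 8
Reactants: 15 (4S,5R)-4-{(3E,7S)-9-[(tert-butyldiphenylsilyl)oxy]-3,7-dimethylnon-3-en-1-yl}-3,5-dimethyloxolan-2-one; 16 2,3-bis(phenylsulfonyl)prop-1-ene
Product: 18 (3S,4S,5R)-4-{(3E,7S)-9-[(tert-butyldiphenylsilyl)oxy]-3,7-dimethylnon-3-en-1-yl}-3,5-dimethyl-3-[2-(phenylsulfonyl)prop-2-en-1-yl]oxolan-2-one, via lithium enolate 17 (not isolated)
Conditions: LiN(i-Pr)2 (commercial solution), THF, −78 °C; then 16, −78 → −40 °C
Reagents that add atoms: none
Why: Lactone enolate alkylation by addition–elimination (SN2′) on the bis-sulfone; the electrophile should enter anti to the adjacent C5 side chain, which sets the C4 quaternary centre with the methyl group cis and the sulfonylallyl arm trans to that chain.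

Step 9
Reactants: 18 (3S,4S,5R)-4-{(3E,7S)-9-[(tert-butyldiphenylsilyl)oxy]-3,7-dimethylnon-3-en-1-yl}-3,5-dimethyl-3-[2-(phenylsulfonyl)prop-2-en-1-yl]oxolan-2-one
Product: 21 (2S,3S,6E,10S)-3-acetyl-12-[(tert-butyldiphenylsilyl)oxy]-2,6,10-trimethyl-2-[2-(phenylsulfonyl)prop-2-en-1-yl]dodec-6-enoic acid, via lithium carboxylate 19 (not isolated), via hydroxy acid 20 (not isolated)
Conditions: LiOH·H2O, THF/H2O, 0 °C → rt; then H2SO4 to pH 3 at 0 °C, CrO3/H2SO4 (Jones reagent), acetone, 0 °C
Reagents that add atoms: lithium hydroxide, [Li+].[OH-]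
Why: Saponification of the γ-lactone followed at once by Jones oxidation of the freed secondary alcohol, before it can close back, turns the template stereocentre into the C10 methyl ketone; the α-substituted vinyl sulfone is a poor acceptor for hydroxide at this temperature and any re-formed 18 can be recycled.

Step 10
Reactants: 21 (2S,3S,6E,10S)-3-acetyl-12-[(tert-butyldiphenylsilyl)oxy]-2,6,10-trimethyl-2-[2-(phenylsulfonyl)prop-2-en-1-yl]dodec-6-enoic acid
Product: 22 2-(trimethylsilyl)ethyl (2S,3S,6E,10S)-3-acetyl-12-[(tert-butyldiphenylsilyl)oxy]-2,6,10-trimethyl-2-[2-(phenylsulfonyl)prop-2-en-1-yl]dodec-6-enoate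
Conditions: Me3SiCH2CH2OH, PPh3, DIAD, THF, 0 °C → rt
Reagents that add atoms: 2-(trimethylsilyl)ethanol, C[Si](C)(C)CCO
Why: Mitsunobu esterification, in which the hindered carboxylate is only the nucleophile toward the activated primary alcohol, gives a fluoride-labile ester under neutral conditions that do not epimerise C5.

Step 11
Reactants: 22 2-(trimethylsilyl)ethyl (2S,3S,6E,10S)-3-acetyl-12-[(tert-butyldiphenylsilyl)oxy]-2,6,10-trimethyl-2-[2-(phenylsulfonyl)prop-2-en-1-yl]dodec-6-enoate
Product: 24 2-(trimethylsilyl)ethyl (2S)-2-{(1S,2S,3S)-3-[(3S)-5-[(tert-butyldiphenylsilyl)oxy]-3-methylpentyl]-2-[(2-methoxy-2-oxoacetyl)oxy]-2-methyl-4-methylidenecyclohexyl}-2-methyl-4-(phenylsulfonyl)pent-4-enoate, via aluminium alkoxide 23 (not isolated)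
Conditions: Me2AlCl (2.5 equiv), CH2Cl2, −78 → −40 °C; then pyridine, DMAP, ClCOCO2Me, −78 → 0 °C
Reagents that add atoms: methyl chlorooxoacetate, COC(=O)C(Cl)=O
Why: Intramolecular carbonyl-ene reaction of the methyl ketone (tether on the central carbon of the ene unit) closes ring B through a chair transition state with the C5 substituent and the (E)-derived C9 side chain both equatorial, which sets C9 and delivers the C8(17) methylidene group by hydrogen transfer from C17; the tertiary aluminium alkoxide is acylated in the same flask before it can attack the ester, and the C10 configuration (oxygen expected axial) is irrelevant.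

Step 12
Reactants: 24 2-(trimethylsilyl)ethyl (2S)-2-{(1S,2S,3S)-3-[(3S)-5-[(tert-butyldiphenylsilyl)oxy]-3-methylpentyl]-2-[(2-methoxy-2-oxoacetyl)oxy]-2-methyl-4-methylidenecyclohexyl}-2-methyl-4-(phenylsulfonyl)pent-4-enoate
Product: 25 cesium 2-{[(1S,2S,6S)-2-[(3S)-5-[(tert-butyldiphenylsilyl)oxy]-3-methylpentyl]-1-methyl-3-methylidene-6-{(2S)-2-methyl-1-oxo-4-(phenylsulfonyl)-1-[2-(trimethylsilyl)ethoxy]pent-4-en-2-yl}cyclohexyl]oxy}-2-oxoacetate
Conditions: CsOH·H2O (1.0 equiv), THF/H2O, rt
Reagents that add atoms: cesium hydroxide, [Cs+].[OH-]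
Why: The methyl oxalate is by far the most electrophilic ester and should be hydrolysed selectively, leaving the hindered silylethyl ester intact.

Step 13
Reactants: 25 cesium oxalate of the ring B tertiary alcohol
Product: 26 2-(trimethylsilyl)ethyl (4S,5R,9S,10R,13S)-15-[(tert-butyldiphenylsilyl)oxy]-2-(phenylsulfonyl)labd-8(17)-en-19-oate
Conditions: Ir[dF(CF3)ppy]2(dtbbpy)PF6 (1 mol %), H2O (10 equiv), DME/DMF 3:1, 0.01 M, blue LEDs, 60 °C
Reagents that add atoms: none
Why: The photoexcited iridium complex oxidises the oxalate carboxylate, which loses two molecules of CO2 to give the tertiary C10 radical; this adds to the unsubstituted terminus C1 of the vinyl sulfone, and the resulting α-sulfonyl radical is reduced by the reduced photocatalyst and protonated by water. The closest known reaction type is the redox-neutral photocatalytic Giese coupling of tert-alkyl cesium oxalates with electron-poor alkenes, run here intramolecularly. Ring A closes in the 6-endo-trig mode, preferred over 5-exo attack at C2 because C2 is fully substituted and carries the sulfonyl group that polarises the alkene toward attack at C1. The C10 stereocentre is controlled by a chair–chair transition state like that of the second ring closure of a polyene cyclisation: ring B keeps its C5 and C9 substituents equatorial, C1 bonds on the equatorial side of the radical and the C20 methyl group becomes axial, which gives the trans ring fusion, whereas the cis closure would need an axial C5–C6 bond on the forming ring and a syn-diaxial C18/C20 contact. The step needs radical formation only at C10 and closure faster than hydrogen abstraction; the first is secured because the oxalate is the only group the catalyst can oxidise, the second by the short tether and the persistence of the hindered tertiary radical. The C2 epimers are of no consequence because the sulfonyl group is removed in step 14.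

Step 14
Reactants: 26 2-(trimethylsilyl)ethyl (4S,5R,9S,10R,13S)-15-[(tert-butyldiphenylsilyl)oxy]-2-(phenylsulfonyl)labd-8(17)-en-19-oate
Product: 27 2-(trimethylsilyl)ethyl (4S,5R,9S,10R,13S)-15-[(tert-butyldiphenylsilyl)oxy]labd-8(17)-en-19-oate
Conditions: Na(Hg) (6 % Na), Na2HPO4, MeOH/THF, −20 °C → rt
Reagents that add atoms: none
Why: Buffered reductive desulfonylation of the secondary alkyl phenyl sulfone leaves C2 as CH2 and should spare the hindered ester, the silyl ether and the 1,1-disubstituted alkene.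

Step 15
Reactants: 27 2-(trimethylsilyl)ethyl (4S,5R,9S,10R,13S)-15-[(tert-butyldiphenylsilyl)oxy]labd-8(17)-en-19-oate
Product: 28 (4S,5R,9S,10R,13S)-15-hydroxylabd-8(17)-en-19-oic acid (imbricatolic acid)
Conditions: Bu4NF (4 equiv), THF, rt → 45 °C; then dilute aq. HCl to pH 4
Reagents that add atoms: none
Why: Fluoride removes both silicon-based groups in one operation, the silyl ether by Si–O cleavage and the axial C19 ester by fragmentation at silicon, which does not depend on access to the hindered carbonyl.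

Step 16
Reactants: 28 (4S,5R,9S,10R,13S)-15-hydroxylabd-8(17)-en-19-oic acid
Product: 29 (4S,5R,9S,10R,13S)-15-(formyloxy)labd-8(17)-en-19-oic acid
Conditions: HCO2CH2CF3 (excess), THF, 65 °C
Reagents that add atoms: 2,2,2-trifluoroethyl formate, O=COCC(F)(F)F
Why: Transformylation of the unhindered primary alcohol under neutral conditions that leave the free carboxylic acid and the acid-sensitive exocyclic alkene untouched.

**Compound list**

1 | (S)-citronellol, (3S)-3,7-dimethyloct-6-en-1-ol | CC(C)=CCC[C@H](C)CCO | starting material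
2 | tert-butyl{[(3S)-3,7-dimethyloct-6-en-1-yl]oxy}diphenylsilane | CC(C)=CCC[C@H](C)CCO[Si](c1ccccc1)(c1ccccc1)C(C)(C)C | intermediate
3 | (4S)-6-[(tert-butyldiphenylsilyl)oxy]-4-methylhexanal | O=CCC[C@H](C)CCO[Si](c1ccccc1)(c1ccccc1)C(C)(C)C | intermediate
4 | prop-1-en-2-ylmagnesium bromide | CC(=C)[Mg]Br | starting material
5 | bromomagnesium (6S)-8-[(tert-butyldiphenylsilyl)oxy]-2,6-dimethyloct-1-en-3-olate (both C3 epimers) | CC(=C)C(O[Mg]Br)CC[C@H](C)CCO[Si](c1ccccc1)(c1ccccc1)C(C)(C)C | intermediate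
6 | (6S)-8-[(tert-butyldiphenylsilyl)oxy]-2,6-dimethyloct-1-en-3-yl acetate (both C3 epimers) | CC(=C)C(OC(C)=O)CC[C@H](C)CCO[Si](c1ccccc1)(c1ccccc1)C(C)(C)C | intermediate
7 | trimethylsilyl ketene acetal of 6, (6S)-8-[(tert-butyldiphenylsilyl)oxy]-2,6-dimethyloct-1-en-3-yl 1-[(trimethylsilyl)oxy]ethenyl ether | C=C(O[Si](C)(C)C)OC(C(C)=C)CC[C@H](C)CCO[Si](c1ccccc1)(c1ccccc1)C(C)(C)C | intermediate
8 | trimethylsilyl (4E,8S)-10-[(tert-butyldiphenylsilyl)oxy]-4,8-dimethyldec-4-enoate | C[Si](C)(C)OC(=O)CC/C(C)=C/CC[C@H](C)CCO[Si](c1ccccc1)(c1ccccc1)C(C)(C)C | intermediate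
9 | (4E,8S)-10-[(tert-butyldiphenylsilyl)oxy]-4,8-dimethyldec-4-enoic acid | OC(=O)CC/C(C)=C/CC[C@H](C)CCO[Si](c1ccccc1)(c1ccccc1)C(C)(C)C | intermediate
10 | (2R)-but-3-en-2-ol | C[C@H](C=C)O | starting material
11 | methacryloyl chloride, 2-methylprop-2-enoyl chloride | CC(=C)C(Cl)=O | starting material
12 | (2R)-but-3-en-2-yl 2-methylprop-2-enoate | C[C@H](C=C)OC(=O)C(C)=C | intermediate
13 | (5R)-3,5-dimethylfuran-2(5H)-one | C[C@H]1OC(=O)C(C)=C1 | intermediate
14 | 1,3-dioxoisoindolin-2-yl (4E,8S)-10-[(tert-butyldiphenylsilyl)oxy]-4,8-dimethyldec-4-enoate | O=C(CC/C(C)=C/CC[C@H](C)CCO[Si](c1ccccc1)(c1ccccc1)C(C)(C)C)ON1C(=O)c2ccccc2C1=O | intermediate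
15 | (4S,5R)-4-{(3E,7S)-9-[(tert-butyldiphenylsilyl)oxy]-3,7-dimethylnon-3-en-1-yl}-3,5-dimethyloxolan-2-one (4,5-trans; both C3 epimers) | C[C@H]1OC(=O)C(C)[C@@H]1CC/C(C)=C/CC[C@H](C)CCO[Si](c2ccccc2)(c2ccccc2)C(C)(C)C | intermediate
16 | 2,3-bis(phenylsulfonyl)prop-1-ene | C=C(CS(=O)(=O)c1ccccc1)S(=O)(=O)c1ccccc1 | starting material
17 | lithium enolate of 15 | [Li+].C[C@H]1OC([O-])=C(C)[C@@H]1CC/C(C)=C/CC[C@H](C)CCO[Si](c2ccccc2)(c2ccccc2)C(C)(C)C | intermediate
18 | (3S,4S,5R)-4-{(3E,7S)-9-[(tert-butyldiphenylsilyl)oxy]-3,7-dimethylnon-3-en-1-yl}-3,5-dimethyl-3-[2-(phenylsulfonyl)prop-2-en-1-yl]oxolan-2-one | C[C@H]1OC(=O)[C@@](C)(CC(=C)S(=O)(=O)c2ccccc2)[C@@H]1CC/C(C)=C/CC[C@H](C)CCO[Si](c3ccccc3)(c3ccccc3)C(C)(C)C | intermediate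
19 | lithium (2S,3S,6E,10S)-12-[(tert-butyldiphenylsilyl)oxy]-3-[(1R)-1-hydroxyethyl]-2,6,10-trimethyl-2-[2-(phenylsulfonyl)prop-2-en-1-yl]dodec-6-enoate | [Li+].[O-]C(=O)[C@@](C)(CC(=C)S(=O)(=O)c1ccccc1)[C@@H]([C@@H](C)O)CC/C(C)=C/CC[C@H](C)CCO[Si](c1ccccc1)(c1ccccc1)C(C)(C)C | intermediate
20 | (2S,3S,6E,10S)-12-[(tert-butyldiphenylsilyl)oxy]-3-[(1R)-1-hydroxyethyl]-2,6,10-trimethyl-2-[2-(phenylsulfonyl)prop-2-en-1-yl]dodec-6-enoic acid | OC(=O)[C@@](C)(CC(=C)S(=O)(=O)c1ccccc1)[C@@H]([C@@H](C)O)CC/C(C)=C/CC[C@H](C)CCO[Si](c1ccccc1)(c1ccccc1)C(C)(C)C | intermediate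
21 | (2S,3S,6E,10S)-3-acetyl-12-[(tert-butyldiphenylsilyl)oxy]-2,6,10-trimethyl-2-[2-(phenylsulfonyl)prop-2-en-1-yl]dodec-6-enoic acid | OC(=O)[C@@](C)(CC(=C)S(=O)(=O)c1ccccc1)[C@@H](C(C)=O)CC/C(C)=C/CC[C@H](C)CCO[Si](c1ccccc1)(c1ccccc1)C(C)(C)C | intermediate
22 | 2-(trimethylsilyl)ethyl (2S,3S,6E,10S)-3-acetyl-12-[(tert-butyldiphenylsilyl)oxy]-2,6,10-trimethyl-2-[2-(phenylsulfonyl)prop-2-en-1-yl]dodec-6-enoate | C[Si](C)(C)CCOC(=O)[C@@](C)(CC(=C)S(=O)(=O)c1ccccc1)[C@@H](C(C)=O)CC/C(C)=C/CC[C@H](C)CCO[Si](c1ccccc1)(c1ccccc1)C(C)(C)C | intermediate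
23 | chloro(methyl)aluminium alkoxide of 2-(trimethylsilyl)ethyl (2S)-2-{(1S,2S,3S)-3-[(3S)-5-[(tert-butyldiphenylsilyl)oxy]-3-methylpentyl]-2-hydroxy-2-methyl-4-methylidenecyclohexyl}-2-methyl-4-(phenylsulfonyl)pent-4-enoate | C=C1CC[C@@H]([C@@](C)(C(=O)OCC[Si](C)(C)C)CC(=C)S(=O)(=O)c2ccccc2)[C@](O[Al](C)Cl)(C)[C@H]1CC[C@H](C)CCO[Si](c2ccccc2)(c2ccccc2)C(C)(C)C | intermediate
24 | 2-(trimethylsilyl)ethyl (2S)-2-{(1S,2S,3S)-3-[(3S)-5-[(tert-butyldiphenylsilyl)oxy]-3-methylpentyl]-2-[(2-methoxy-2-oxoacetyl)oxy]-2-methyl-4-methylidenecyclohexyl}-2-methyl-4-(phenylsulfonyl)pent-4-enoate | C=C1CC[C@@H]([C@@](C)(C(=O)OCC[Si](C)(C)C)CC(=C)S(=O)(=O)c2ccccc2)[C@](OC(=O)C(=O)OC)(C)[C@H]1CC[C@H](C)CCO[Si](c2ccccc2)(c2ccccc2)C(C)(C)C | intermediate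
25 | cesium oxalate half ester of the same tertiary alcohol (cesium salt of the acid corresponding to 24) | [Cs+].C=C1CC[C@@H]([C@@](C)(C(=O)OCC[Si](C)(C)C)CC(=C)S(=O)(=O)c2ccccc2)[C@](OC(=O)C([O-])=O)(C)[C@H]1CC[C@H](C)CCO[Si](c2ccccc2)(c2ccccc2)C(C)(C)C | intermediate
26 | 2-(trimethylsilyl)ethyl (4S,5R,9S,10R,13S)-15-[(tert-butyldiphenylsilyl)oxy]-2-(phenylsulfonyl)labd-8(17)-en-19-oate (trans-decalin; both C2 epimers) | C=C1CC[C@@H]2[C@](C)(CC(S(=O)(=O)c3ccccc3)C[C@]2(C)C(=O)OCC[Si](C)(C)C)[C@H]1CC[C@H](C)CCO[Si](c4ccccc4)(c4ccccc4)C(C)(C)C | intermediate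
27 | 2-(trimethylsilyl)ethyl (4S,5R,9S,10R,13S)-15-[(tert-butyldiphenylsilyl)oxy]labd-8(17)-en-19-oate | C=C1CC[C@@H]2[C@](C)(CCC[C@]2(C)C(=O)OCC[Si](C)(C)C)[C@H]1CC[C@H](C)CCO[Si](c3ccccc3)(c3ccccc3)C(C)(C)C | intermediate
28 | (4S,5R,9S,10R,13S)-15-hydroxylabd-8(17)-en-19-oic acid (imbricatolic acid) | C=C1CC[C@@H]2[C@](C)(CCC[C@]2(C)C(=O)O)[C@H]1CC[C@H](C)CCO | intermediate
29 | (4S,5R,9S,10R,13S)-15-(formyloxy)labd-8(17)-en-19-oic acid | C=C1CC[C@@H]2[C@](C)(CCC[C@]2(C)C(=O)O)[C@H]1CC[C@H](C)CCOC=O | target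

**Step count.** Total: 16 steps. Longest linear sequence: 14 steps (steps 1–4 and 7–16); steps 5 and 6 form the side branch.

**Steps most likely to fail**

Step 13 (ring closure). The C10 radical may be consumed by hydrogen abstraction, by disproportionation to alkenes or by a 1,5-hydrogen shift from C13 before it reaches C1, and part of it may close on the other face to the cis-fused isomer. Fallback: leave the photocatalytic redox-neutral manifold for a stannane chain reaction that starts one compound earlier. The tert-alkyl methyl oxalate 24 is heated in toluene (110 °C, high dilution) while Bu3SnH and AIBN are added slowly. The stannyl radical adds to the oxalate carbonyl and β-scission frees the same C10 radical in a medium whose only hydrogen donor is kept at very low concentration. The 6-endo closure follows and the α-sulfonyl radical is ended by hydrogen transfer from the stannane. This sets out from 24 and comes back at 26 and makes no new compound.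

Step 11 (ring B closure and oxalate formation). Acylation of the crowded tertiary aluminium alkoxide may lag, so that the alkoxide closes onto the neighbouring ester carbonyl (γ-lactone formation) or the oxalate forms incompletely. Fallback: do without the oxalate. From 22 the carbonyl-ene reaction is run as before but quenched at −78 °C with pH 7 buffer. This gives the neutral tertiary alcohol 2-(trimethylsilyl)ethyl (2S)-2-{(1S,2S,3S)-3-[(3S)-5-[(tert-butyldiphenylsilyl)oxy]-3-methylpentyl]-2-hydroxy-2-methyl-4-methylidenecyclohexyl}-2-methyl-4-(phenylsulfonyl)pent-4-enoate F1, a much poorer nucleophile toward the ester than its alkoxide. F1 is then cyclised directly by a titanium-mediated dehydroxylative Giese reaction (Cp*TiCl3 cat., Zn, Et3SiCl, THF, rt), in which the low-valent titanium alkoxide undergoes C–O homolysis to the same C10 radical. This sets out from 22 and comes back at 26, bypassing 24 and 25.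

Step 7 (C5–C6 bond). The homoallylic primary radical may add only slowly to the trisubstituted butenolide; reversible 3-exo closure to a cyclopropylcarbinyl radical would then scramble the E geometry of the C8=C9 alkene, and hydrogen transfer from the dihydropyridine would give the decarboxylated alkane. Fallback: make the bond by a polar conjugate addition. From 9, the N-acyloxyphthalimide 14 is converted by visible-light iododecarboxylation (LiI, PPh3 cat., acetone, blue LEDs), in which iodine capture is much faster than ring closure of the radical, into the primary iodide tert-butyl{[(3S,6E)-9-iodo-3,7-dimethylnon-6-en-1-yl]oxy}diphenylsilane F2. Magnesium insertion (Mg, THF) gives the Grignard reagent {(3E,7S)-9-[(tert-butyldiphenylsilyl)oxy]-3,7-dimethylnon-3-en-1-yl}magnesium iodide F3. F3 adds to 13 under copper catalysis (CuBr·SMe2 cat., TMSCl, THF, −78 °C) anti to the ring methyl group to give the trimethylsilyl ketene acetal of 15 F4. Dilute aqueous acid then gives 15, where the route is rejoined.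

**Further compounds**

F0 | step 13 | none | none
F1 | step 11 | 2-(trimethylsilyl)ethyl (2S)-2-{(1S,2S,3S)-3-[(3S)-5-[(tert-butyldiphenylsilyl)oxy]-3-methylpentyl]-2-hydroxy-2-methyl-4-methylidenecyclohexyl}-2-methyl-4-(phenylsulfonyl)pent-4-enoate | C=C1CC[C@@H]([C@@](C)(C(=O)OCC[Si](C)(C)C)CC(=C)S(=O)(=O)c2ccccc2)[C@](O)(C)[C@H]1CC[C@H](C)CCO[Si](c2ccccc2)(c2ccccc2)C(C)(C)C
F2 | step 7 | tert-butyl{[(3S,6E)-9-iodo-3,7-dimethylnon-6-en-1-yl]oxy}diphenylsilane | ICC/C(C)=C/CC[C@H](C)CCO[Si](c1ccccc1)(c1ccccc1)C(C)(C)C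
F3 | step 7 | {(3E,7S)-9-[(tert-butyldiphenylsilyl)oxy]-3,7-dimethylnon-3-en-1-yl}magnesium iodide | I[Mg]CC/C(C)=C/CC[C@H](C)CCO[Si](c1ccccc1)(c1ccccc1)C(C)(C)C
F4 | step 7 | trimethylsilyl ketene acetal of 15 | C[C@H]1OC(O[Si](C)(C)C)=C(C)[C@@H]1CC/C(C)=C/CC[C@H](C)CCO[Si](c2ccccc2)(c2ccccc2)C(C)(C)C
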